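# Proposed total synthesis of CNP0237075.1 by aryne–furan Diels–Alder annulation

## Analysis of the target

The target is a 1,2-dihydronaphthalene. Ring A is aromatic and carries a catechol at C7/C8; ring B holds the saturated carboxyl-bearing carbon C1 (on C8a), the aryl-bearing carbon C2 and the C3=C4 enoate (C4 on C4a). Both carboxyl groups are esterified with methyl 3-(3,4-dihydroxyphenyl)lactate. There are four stereocentres: C1 and C2 are both S, with the C1 carboxyl and the C2 aryl group cis. The lactate carbon of the C3 ester is S and that of the C1 ester is R, so the two side chains are antipodal and cannot be attached in one operation. The cis C1/C2 arrangement is expected to be the less stable one, and C1–H is benzylic and α to an ester, so no step after C1 is set may enolise it. Further liabilities are four air-sensitive catechols, a C3=C4 enoate that is open to reduction and hydrogenation, and side-chain α-acyloxy esters that are cleaved by electron-transfer reagents and eliminate under base. The central difficulty is ring A: it is 1,2,3,4-tetrasubstituted with the C1 branch crowded against the C8 oxygen, which electrophilic substitution of a catechol derivative does not deliver. The strategy rests on the C4a–C8a edge of ring A: the two bonds from ring A to ring B (C8a–C1 and C4a–C4) start from adjacent carbons beside the C8 oxygen, the pattern an aryne delivers in one cycloaddition.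

## Retrosynthetic reasoning

**32 from 31.** The eight aryl benzyl ethers are cut last. The catechols are the most fragile groups and should appear only at the end. Hydrogenolysis is excluded by the C3=C4 alkene, so the forward step must be a Lewis-acid debenzylation that uses no base and so leaves C1 untouched.

**31 from 30 and 27.** In the C1 ester the O–C(alkyl) bond is cut, not the acyl–O bond. Forward, the carboxylate of 30 displaces the activated hydroxyl of 27 with inversion. This turns the (S)-alcohol into the (R)-ester that C1 needs, and it never makes the C1 carboxyl an acyl donor, so no ketene or enol path to C1 epimerisation exists.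

**30 from 29, and 29 from 28 and 27.** In the C3 ester the acyl–O bond is cut. Acylation of the same alcohol 27 proceeds with retention and gives the (S)-ester; the acid 28 is an enoic acid with no α-hydrogen. An allyl ester at C1 and a tert-butyl ester at C3 allow the two antipodal side chains to go on one after the other. Both go on after the reductive step, because their α-acyloxy ester units would not survive it.

**28 from 23, and 23 from 21.** The C1–H bond is traced back to a C1–O bond. Forward, the tertiary α-hydroxy ester of 21 is reduced through the enolate 22, and the proton must enter on the face away from the C2 aryl group to give the cis product.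

**21 from 15 and 20.** The C2–aryl bond is cut and the C4–O bond is restored, which leads to the oxygen-bridged bicycle 15. Forward, an arylmetal derived from 20 must add at C2 on the face of the bridging oxygen, and loss of the C4 oxygen then creates the C3=C4 alkene. A chiral catalyst must pick one enantiomer of racemic 15.

**15 from 8 and 13 through 14.** C8a–C1 and C4a–C4 are cut together. This is the only disconnection that makes both ring B attachments of ring A in one step and brings the bridging oxygen needed for the previous operation. Forward, aryne 14 must take up the furan 13 with the ester-bearing furan carbon on C8a.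

**8 from 5, 3, 2 and 1.** The silyl group between the triflate and the C8 oxygen is traced to a bromine that already occupies this position in commercial 1. Halogen–metal exchange then fixes the site. A directed deprotonation would have to choose between ring positions and compete with benzylic metalation.

**13 from 12, 11, 10 and 9.** The furan is traced to a 3-bromo-2-pyrone by ring contraction. With the C5 carboxyl of the pyrone already a tert-butyl ester (11), the two furan carboxyls emerge differentiated in 12.

**20 from 17 and 16; 27 from 26, 25 and 24.** The boronic acid comes from the aryl bromide. The side-chain alcohol comes from the amino acid 24 with retention at the stereocentre.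

## Alternatives that were turned down

**Alternative 1:** The C2–C3 bond is cut. Forward, the C7 phenoxide of the open-chain bis-enoate A2 relays charge to C3 of its cinnamate arm, C3 adds to the β-carbon of the neighbouring α-aryl acrylate, and proton shifts give the dihydronaphthalene A1.

- For: it is an isomerisation with both side chains already in place, and it is shorter and more convergent than the chosen route. On step economy it is stronger.
- Against: A2 contains the same crowded ring A with two different acrylate arms ortho to each other, so the substitution problem is only moved. The extended phenoxide is a weak carbon nucleophile and the addition is reversible. C1 and C2 are set under basic, equilibrating conditions, which favour the trans isomer. The only sources of absolute control are two remote, antipodal lactate centres. The α-acyloxy esters face base throughout.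
- Comparison: the chosen route gives up brevity and sets C2 by a chiral catalyst and C1 by a kinetic protonation without base.

**Alternative 2:** C2–C3 and C1–C2 are cut, so that C2 comes from an aldehyde carbon. Forward, zerovalent palladium inserts into the vinyl iodide A4, the carbene from tosylhydrazone A5 inserts to give an allylpalladium species, and the tethered malonate closes the ring to the 1,1,3-triester A3.

- For: ring A orientation is fixed by the synthesis of A4, so there is no cycloaddition regiochemistry to control. On this point it is stronger than the chosen route. The C2 aryl group comes from a simple aldehyde derivative.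
- Against: A3 has two esters on C1. One must be removed, and the resulting C1–H is then set by a thermal decarboxylation with no lever for the cis isomer. The aryl malonate next to the C8 oxygen is hard to make. Asymmetric induction in this cascade is untested. Three ester groups must be told apart later.
- Comparison: the chosen route makes both ring bonds from two simple partners and controls C1 and C2 in separate, precedented steps.

**Alternative 3:** The temporary bond cut is the O–acyl bond between the C8 oxygen and the C1 carboxyl. Forward, the hydroxy acid A7 (either C1 epimer) is closed to the five-membered peri-lactone A6 and the C1–H, now acidic, is equilibrated by an amine.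

- For: it makes the cis isomer the thermodynamic one, which is a more robust answer to the C1 problem than a kinetic protonation. On this point it is stronger.
- Against: it does not build the skeleton and needs the C8 hydroxyl free while C7 is protected. The lactone must later be opened at the acyl carbon by a hindered, weakly nucleophilic α-hydroxy ester, under conditions that can re-epimerise the opened product.
- Comparison: the chosen route sets C1 kinetically and forms the C1 ester by carboxylate alkylation, so the C1 carboxyl is never activated.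

Key step: step 9

Remark: the sense in which an antipode of the ligand discriminates the enantiomers of 15 cannot be fixed in advance; the first run shows which antipode of BINAP consumes (1S,4S)-15, and step 12 is written for that one.

## Route

Step 1
Reactants: 1 2-bromo-3-hydroxy-4-methoxybenzaldehyde
Product: 2 2-bromo-3,4-dihydroxybenzaldehyde
Conditions: BBr3 (2.5 equiv), CH2Cl2, −78 °C → rt; H2O
Reagents that add atoms: none
Why: Lewis-acid O-demethylation of the aryl methyl ether; the aldehyde and the aryl bromide are inert, and both ring A oxygens can now carry benzyl groups that fall together in step 21.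

Step 2
Reactants: 2 2-bromo-3,4-dihydroxybenzaldehyde
Product: 3 3,4-bis(benzyloxy)-2-bromobenzaldehyde
Conditions: BnBr (2.4 equiv), K2CO3, DMF, 60 °C
Reagents that add atoms: benzyl bromide, BrCc1ccccc1
Why: Williamson ether synthesis on both phenols.

Step 3
Reactants: 3 3,4-bis(benzyloxy)-2-bromobenzaldehyde
Product: 5 3,4-bis(benzyloxy)-2-bromophenol, via aryl formate 4 (not isolated)
Conditions: mCPBA, CH2Cl2, 0 °C → rt; then K2CO3 (cat.), MeOH, rt
Reagents that add atoms: 3-chloroperoxybenzoic acid, OOC(=O)c1cccc(Cl)c1
Why: Baeyer–Villiger (Dakin-type) oxidation, in which the electron-rich aryl group (para benzyloxy) migrates in preference to hydrogen; the formate is then methanolysed.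

Step 4
Reactants: 5 3,4-bis(benzyloxy)-2-bromophenol
Product: 8 3,4-bis(benzyloxy)-2-(trimethylsilyl)phenyl triflate, via silyl ether 6 (not isolated), via lithium phenoxide 7 (not isolated)
Conditions: (Me3Si)2NH, THF, 65 °C, then evaporation; n-BuLi, THF, −100 → −78 °C; Tf2O, −100 °C → rt
Reagents that add atoms: hexamethyldisilazane, C[Si](C)(C)N[Si](C)(C)C; triflic anhydride, O=S(=O)(OS(=O)(=O)C(F)(F)F)C(F)(F)F
Why: O-silylation, bromine–lithium exchange and retro-Brook (1,3 O→C) silyl migration put silicon exactly where the bromine was, and the phenoxide is then triflated; exchange at −100 °C is far faster than benzylic deprotonation.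

Step 5
Reactants: 9 coumalic acid
Product: 10 3-bromo-2-oxo-2H-pyran-5-carboxylic acid
Conditions: Br2 (1.05 equiv), AcOH, 60 °C
Reagents that add atoms: bromine, BrBr
Why: Electrophilic bromination of the 2-pyrone (addition–elimination) at C3, the position activated by the ring oxygen that is not blocked by the carboxyl; it is done on the free acid so that the HBr formed meets no acid-labile ester.

Step 6
Reactants: 10 3-bromo-2-oxo-2H-pyran-5-carboxylic acid
Product: 11 tert-butyl 3-bromo-2-oxo-2H-pyran-5-carboxylate
Conditions: t-BuOC(=NH)CCl3 (2 equiv), BF3·OEt2 (cat.), CH2Cl2/cyclohexane, rt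
Reagents that add atoms: tert-butyl 2,2,2-trichloroacetimidate, CC(C)(C)OC(=N)C(Cl)(Cl)Cl
Why: Acid-catalysed tert-butylation of the carboxylic acid by the trichloroacetimidate; no nucleophile or base is present that could open the pyrone.

Step 7
Reactants: 11 tert-butyl 3-bromo-2-oxo-2H-pyran-5-carboxylate
Product: 12 4-(tert-butoxycarbonyl)furan-2-carboxylic acid
Conditions: KOH (3 equiv), THF/H2O, 0 °C → rt; then cold 1 M HCl to pH 3
Reagents that add atoms: potassium hydroxide, [K+].[OH-]
Why: Ring contraction of a 3-halo-2-pyrone to a 2-furoic acid (Perkin-type rearrangement): hydroxide opens the lactone and the enolate oxygen displaces the vinylic bromide by addition–elimination. The tert-butyl ester resists hydroxide, so the two carboxyl groups emerge differentiated.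

Step 8
Reactants: 12 4-(tert-butoxycarbonyl)furan-2-carboxylic acid
Product: 13 2-allyl 4-tert-butyl furan-2,4-dicarboxylate
Conditions: allyl bromide, K2CO3, DMF, rt
Reagents that add atoms: allyl bromide, C=CCBr
Why: O-alkylation of the carboxylate; the allyl ester is later removable under neutral conditions beside the tert-butyl ester.

Step 9
Reactants: 8 3,4-bis(benzyloxy)-2-(trimethylsilyl)phenyl triflate; 13 2-allyl 4-tert-butyl furan-2,4-dicarboxylate
Product: 15 1-allyl 3-tert-butyl (1S,4S)-7,8-bis(benzyloxy)-1,4-dihydro-1,4-epoxynaphthalene-1,3-dicarboxylate (formed as the racemate), via aryne 14 (not isolated)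
Conditions: CsF (3 equiv), 13 (2.5 equiv), MeCN, rt, 8 added over 4 h; excess 13 recovered
Reagents that add atoms: none
Why: Fluoride removes the trimethylsilyl group of 8 and triflate leaves, giving aryne 14, which the furan diene of 13 traps in a concerted, asynchronous [4+2] cycloaddition (aryne–furan Diels–Alder reaction of o-silylaryl triflates, a well-established reaction type). The single ring-forming event closes ring B (C1–C2–C3–C4–C4a–C8a) and with it the five-membered 1,4-epoxy ring (O–C1–C8a–C4a–C4); both come from the same suprafacial addition across furan C2 and C5. C1 and C4 become stereocentres whose relative configuration is dictated by the bicycle; 14 is planar and the furan faces are equivalent, so 15 forms as the racemate and absolute control is left to step 12. The selectivity the step needs is orientational: the ester-bearing furan carbon must bond to C8a. The handles are the C8 benzyloxy group, which distorts 14 so that C4a bonds first, and the furan HOMO, whose larger terminal coefficient lies at the unsubstituted carbon, so that the leading bond is C4a–C4 and the lagging bond C8a–C1 forms beside the ether at long distance with little steric cost. A charge-separated reading of the same transition state argues the other way, because the two acceptors resist positive charge at the furan carbons that become C1 and C3; the orientation is therefore the first item in the risk list and is to be assigned (NOE between H4 and H5) before material is carried on. The conditions are non-basic and leave both esters untouched.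

Step 10
Reactants: 16 4-bromocatechol
Product: 17 1,2-bis(benzyloxy)-4-bromobenzene
Conditions: BnBr (2.4 equiv), K2CO3, DMF, 60 °C
Reagents that add atoms: benzyl bromide, BrCc1ccccc1
Why: Williamson ether synthesis on both phenols.

Step 11
Reactants: 17 1,2-bis(benzyloxy)-4-bromobenzene
Product: 20 [3,4-bis(benzyloxy)phenyl]boronic acid, via aryllithium 18 (not isolated), via lithium borate 19 (not isolated)
Conditions: n-BuLi, THF, −78 °C; B(Oi-Pr)3, −78 °C → rt; 1 M HCl
Reagents that add atoms: triisopropyl borate, CC(C)OB(OC(C)C)OC(C)C; water, O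
Why: Bromine–lithium exchange, borylation of the aryllithium and hydrolysis of the borate.

Step 12
Reactants: 15 1-allyl 3-tert-butyl (1S,4S)-7,8-bis(benzyloxy)-1,4-dihydro-1,4-epoxynaphthalene-1,3-dicarboxylate (racemate); 20 [3,4-bis(benzyloxy)phenyl]boronic acid
Product: 21 1-allyl 3-tert-butyl (1S,2S)-7,8-bis(benzyloxy)-2-[3,4-bis(benzyloxy)phenyl]-1-hydroxy-1,2-dihydronaphthalene-1,3-dicarboxylate
Conditions: [Rh(cod)Cl]2 (2.5 mol%), BINAP (5.5 mol%; the enantiomer that delivers 21), 20 (0.6 equiv, in portions), Cs2CO3 (0.5 equiv), THF/H2O 10:1, rt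
Reagents that add atoms: none
Why: Rhodium-catalysed arylative ring opening of an oxabenzonorbornadiene with an arylboronic acid, here also a conjugate addition to the strained enoate: the aryl–rhodium species adds from the exo face (the face of the bridging oxygen) with the aryl group at C2, the β-carbon of the enoate, and the rhodium enolate at C3 expels the C4 oxygen to give the C3=C4 alkene and the C1 alkoxide. Exo delivery sets C2 with the aryl group cis to the C1 hydroxyl; since the site of attack is fixed by the enoate, the chiral catalyst can only discriminate between the enantiomers of 15 and is used to consume the (1S,4S)-enantiomer (kinetic resolution), leaving the (1R,4R)-enantiomer behind.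

Step 13
Reactants: 21 1-allyl 3-tert-butyl (1S,2S)-7,8-bis(benzyloxy)-2-[3,4-bis(benzyloxy)phenyl]-1-hydroxy-1,2-dihydronaphthalene-1,3-dicarboxylate
Product: 23 1-allyl 3-tert-butyl (1S,2S)-7,8-bis(benzyloxy)-2-[3,4-bis(benzyloxy)phenyl]-1,2-dihydronaphthalene-1,3-dicarboxylate, via samarium enolate 22 (not isolated)
Conditions: SmI2 (2.1 equiv), HMPA (8 equiv), THF, −78 → −20 °C, no proton source; then AcOH in THF, −78 °C
Reagents that add atoms: none
Why: Reductive cleavage of an α-hydroxy ester by SmI2: electron transfer to the chelated, benzylic α-hydroxy ester expels hydroxide and a second electron gives the enolate, while the electron-rich enoate, which has no leaving group, is reduced only reversibly as long as no proton donor is present. Kinetic protonation of the enolate takes place on the face opposite the pseudoaxial C2 aryl group, which puts H1 trans to the aryl group and the C1 ester cis to it.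

Step 14
Reactants: 24 L-DOPA
Product: 25 (2S)-3-(3,4-dihydroxyphenyl)-2-hydroxypropanoic acid
Conditions: NaNO2 (1.5 equiv), 1 M H2SO4, 0 °C → rt, under N2
Reagents that add atoms: water, O
Why: Diazotisation of the α-amino acid; the carboxylate displaces nitrogen to an α-lactone, which water opens, so two inversions give net retention and the (S)-hydroxy acid.

Step 15
Reactants: 25 (2S)-3-(3,4-dihydroxyphenyl)-2-hydroxypropanoic acid
Product: 26 methyl (2S)-3-(3,4-dihydroxyphenyl)-2-hydroxypropanoate
Conditions: MeOH, H2SO4 (cat.), reflux, under N2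
Reagents that add atoms: methanol, CO
Why: Fischer esterification; the stereocentre is not touched under acid.

Step 16
Reactants: 26 methyl (2S)-3-(3,4-dihydroxyphenyl)-2-hydroxypropanoate
Product: 27 methyl (2S)-3-[3,4-bis(benzyloxy)phenyl]-2-hydroxypropanoate
Conditions: BnBr (2.2 equiv), K2CO3, acetone, reflux
Reagents that add atoms: benzyl bromide, BrCc1ccccc1
Why: Williamson ether synthesis, selective for the phenols because carbonate does not deprotonate the secondary alcohol.

Step 17
Reactants: 23 1-allyl 3-tert-butyl (1S,2S)-7,8-bis(benzyloxy)-2-[3,4-bis(benzyloxy)phenyl]-1,2-dihydronaphthalene-1,3-dicarboxylate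
Product: 28 (1S,2S)-1-[(allyloxy)carbonyl]-7,8-bis(benzyloxy)-2-[3,4-bis(benzyloxy)phenyl]-1,2-dihydronaphthalene-3-carboxylic acid
Conditions: TFA/CH2Cl2 1:4, 0 °C
Reagents that add atoms: none
Why: Acidolysis of the tert-butyl ester (loss of isobutene); the acidic, non-enolising medium leaves C1, the allyl ester and the aryl benzyl ethers intact.

Step 18
Reactants: 28 (1S,2S)-1-[(allyloxy)carbonyl]-7,8-bis(benzyloxy)-2-[3,4-bis(benzyloxy)phenyl]-1,2-dihydronaphthalene-3-carboxylic acid; 27 methyl (2S)-3-[3,4-bis(benzyloxy)phenyl]-2-hydroxypropanoate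
Product: 29 1-allyl 3-[(2S)-3-[3,4-bis(benzyloxy)phenyl]-1-methoxy-1-oxopropan-2-yl] (1S,2S)-7,8-bis(benzyloxy)-2-[3,4-bis(benzyloxy)phenyl]-1,2-dihydronaphthalene-1,3-dicarboxylate
Conditions: EDC·HCl (1.5 equiv), DMAP (0.2 equiv), 27 (1.2 equiv), CH2Cl2, 0 °C → rt
Reagents that add atoms: none
Why: Steglich esterification: the activated acyl group is an enoyl group without α-hydrogen and the alcohol oxygen is acylated with retention, which gives the (S)-configured ester at the C3 carboxyl. Catalytic DMAP is too weak a base to enolise the C1 allyl ester.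

Step 19
Reactants: 29 1-allyl 3-[(2S)-3-[3,4-bis(benzyloxy)phenyl]-1-methoxy-1-oxopropan-2-yl] (1S,2S)-7,8-bis(benzyloxy)-2-[3,4-bis(benzyloxy)phenyl]-1,2-dihydronaphthalene-1,3-dicarboxylate
Product: 30 (1S,2S)-7,8-bis(benzyloxy)-2-[3,4-bis(benzyloxy)phenyl]-3-({[(2S)-3-[3,4-bis(benzyloxy)phenyl]-1-methoxy-1-oxopropan-2-yl]oxy}carbonyl)-1,2-dihydronaphthalene-1-carboxylic acid
Conditions: Pd(PPh3)4 (5 mol%), p-TolSO2Na (1.5 equiv), THF/MeOH, rt; dilute HCl work-up
Reagents that add atoms: none
Why: Tsuji–Trost deallylation by zerovalent palladium with a non-basic sulfinate as allyl acceptor; the carboxylate that forms cannot enolise, so C1 is safe, and the side-chain ester is not allylic and stays.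

Step 20
Reactants: 30 (1S,2S)-7,8-bis(benzyloxy)-2-[3,4-bis(benzyloxy)phenyl]-3-({[(2S)-3-[3,4-bis(benzyloxy)phenyl]-1-methoxy-1-oxopropan-2-yl]oxy}carbonyl)-1,2-dihydronaphthalene-1-carboxylic acid; 27 methyl (2S)-3-[3,4-bis(benzyloxy)phenyl]-2-hydroxypropanoate
Product: 31 1-[(2R)-3-[3,4-bis(benzyloxy)phenyl]-1-methoxy-1-oxopropan-2-yl] 3-[(2S)-3-[3,4-bis(benzyloxy)phenyl]-1-methoxy-1-oxopropan-2-yl] (1S,2S)-7,8-bis(benzyloxy)-2-[3,4-bis(benzyloxy)phenyl]-1,2-dihydronaphthalene-1,3-dicarboxylate
Conditions: PPh3 (1.5 equiv), DIAD (1.5 equiv), 27 (1.3 equiv), toluene, 0 °C → rt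
Reagents that add atoms: none
Why: Mitsunobu esterification: the carboxylate of 30 displaces the oxyphosphonium group of 27 in an SN2 step with inversion, which turns the (S)-alcohol into the (R)-configured ester required at C1. The C1 carboxyl is never made an acyl donor, so no ketene or enol path to epimerisation at C1 opens.

Step 21
Reactants: 31 1-[(2R)-3-[3,4-bis(benzyloxy)phenyl]-1-methoxy-1-oxopropan-2-yl] 3-[(2S)-3-[3,4-bis(benzyloxy)phenyl]-1-methoxy-1-oxopropan-2-yl] (1S,2S)-7,8-bis(benzyloxy)-2-[3,4-bis(benzyloxy)phenyl]-1,2-dihydronaphthalene-1,3-dicarboxylate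
Product: 32 CNP0237075.1, 1-[(2R)-3-(3,4-dihydroxyphenyl)-1-methoxy-1-oxopropan-2-yl] 3-[(2S)-3-(3,4-dihydroxyphenyl)-1-methoxy-1-oxopropan-2-yl] (1S,2S)-2-(3,4-dihydroxyphenyl)-7,8-dihydroxy-1,2-dihydronaphthalene-1,3-dicarboxylate
Conditions: BCl3 (20 equiv), C6HMe5 (30 equiv), CH2Cl2, −78 °C; MeOH quench at −78 °C
Reagents that add atoms: none
Why: Lewis-acid cleavage of the eight aryl benzyl ethers with pentamethylbenzene as a non-basic scavenger for the benzyl cation; the low temperature and the absence of base preserve the esters, the C3=C4 alkene (which hydrogenolysis would saturate) and the cis C1/C2 relationship.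

## Compound list

1 | 2-bromo-3-hydroxy-4-methoxybenzaldehyde | O=Cc1ccc(OC)c(O)c1Br | starting material
2 | 2-bromo-3,4-dihydroxybenzaldehyde | O=Cc1ccc(O)c(O)c1Br | intermediate
3 | 3,4-bis(benzyloxy)-2-bromobenzaldehyde | O=Cc1ccc(OCc2ccccc2)c(OCc2ccccc2)c1Br | intermediate
4 | 3,4-bis(benzyloxy)-2-bromophenyl formate | O=COc1ccc(OCc2ccccc2)c(OCc2ccccc2)c1Br | intermediate (not isolated)
5 | 3,4-bis(benzyloxy)-2-bromophenol | Oc1ccc(OCc2ccccc2)c(OCc2ccccc2)c1Br | intermediate
6 | [3,4-bis(benzyloxy)-2-bromophenoxy]trimethylsilane | C[Si](C)(C)Oc1ccc(OCc2ccccc2)c(OCc2ccccc2)c1Br | intermediate (not isolated)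
7 | lithium 3,4-bis(benzyloxy)-2-(trimethylsilyl)phenoxide | [Li+].[O-]c1ccc(OCc2ccccc2)c(OCc2ccccc2)c1[Si](C)(C)C | intermediate (not isolated)
8 | 3,4-bis(benzyloxy)-2-(trimethylsilyl)phenyl triflate | C[Si](C)(C)c1c(OCc2ccccc2)c(OCc2ccccc2)ccc1OS(=O)(=O)C(F)(F)F | intermediate
9 | coumalic acid | OC(=O)C1=COC(=O)C=C1 | starting material
10 | 3-bromo-2-oxo-2H-pyran-5-carboxylic acid | OC(=O)C1=COC(=O)C(Br)=C1 | intermediate
11 | tert-butyl 3-bromo-2-oxo-2H-pyran-5-carboxylate | CC(C)(C)OC(=O)C1=COC(=O)C(Br)=C1 | intermediate
12 | 4-(tert-butoxycarbonyl)furan-2-carboxylic acid | OC(=O)c1cc(C(=O)OC(C)(C)C)co1 | intermediate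
13 | 2-allyl 4-tert-butyl furan-2,4-dicarboxylate | C=CCOC(=O)c1cc(C(=O)OC(C)(C)C)co1 | intermediate
14 | 3,4-bis(benzyloxy)benzyne | C1#CC(OCc2ccccc2)=C(OCc2ccccc2)C=C1 | intermediate (not isolated)
15 | 1-allyl 3-tert-butyl (1S,4S)-7,8-bis(benzyloxy)-1,4-dihydro-1,4-epoxynaphthalene-1,3-dicarboxylate (racemate; the enantiomer shown is the one consumed in step 12) | C=CCOC(=O)[C@@]12O[C@@H](c3ccc(OCc4ccccc4)c(OCc4ccccc4)c31)C(C(=O)OC(C)(C)C)=C2 | intermediate
16 | 4-bromocatechol | Oc1ccc(Br)cc1O | starting material
17 | 1,2-bis(benzyloxy)-4-bromobenzene | Brc1ccc(OCc2ccccc2)c(OCc2ccccc2)c1 | intermediate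
18 | [3,4-bis(benzyloxy)phenyl]lithium | [Li]c1ccc(OCc2ccccc2)c(OCc2ccccc2)c1 | intermediate (not isolated)
19 | lithium [3,4-bis(benzyloxy)phenyl]triisopropoxyborate | [Li+].CC(C)O[B-](OC(C)C)(OC(C)C)c1ccc(OCc2ccccc2)c(OCc2ccccc2)c1 | intermediate (not isolated)
20 | [3,4-bis(benzyloxy)phenyl]boronic acid | OB(O)c1ccc(OCc2ccccc2)c(OCc2ccccc2)c1 | intermediate
21 | 1-allyl 3-tert-butyl (1S,2S)-7,8-bis(benzyloxy)-2-[3,4-bis(benzyloxy)phenyl]-1-hydroxy-1,2-dihydronaphthalene-1,3-dicarboxylate (hydroxyl and aryl cis) | CC(C)(C)OC(=O)C1=Cc2ccc(OCc3ccccc3)c(OCc3ccccc3)c2[C@](O)(C(=O)OCC=C)[C@H]1c1ccc(OCc2ccccc2)c(OCc2ccccc2)c1 | intermediate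
22 | samarium enolate of 23 (allyl O-diiodosamarium ketene acetal at C1, C2 as in 21) | CC(C)(C)OC(=O)C1=Cc2ccc(OCc3ccccc3)c(OCc3ccccc3)c2C(=C(O[Sm](I)I)OCC=C)[C@H]1c1ccc(OCc2ccccc2)c(OCc2ccccc2)c1 | intermediate (not isolated)
23 | 1-allyl 3-tert-butyl (1S,2S)-7,8-bis(benzyloxy)-2-[3,4-bis(benzyloxy)phenyl]-1,2-dihydronaphthalene-1,3-dicarboxylate (C1 ester and aryl cis) | CC(C)(C)OC(=O)C1=Cc2ccc(OCc3ccccc3)c(OCc3ccccc3)c2[C@@H](C(=O)OCC=C)[C@H]1c1ccc(OCc2ccccc2)c(OCc2ccccc2)c1 | intermediate
24 | L-DOPA | N[C@@H](Cc1ccc(O)c(O)c1)C(=O)O | starting material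
25 | (2S)-3-(3,4-dihydroxyphenyl)-2-hydroxypropanoic acid | O[C@@H](Cc1ccc(O)c(O)c1)C(=O)O | intermediate
26 | methyl (2S)-3-(3,4-dihydroxyphenyl)-2-hydroxypropanoate | COC(=O)[C@@H](O)Cc1ccc(O)c(O)c1 | intermediate
27 | methyl (2S)-3-[3,4-bis(benzyloxy)phenyl]-2-hydroxypropanoate | COC(=O)[C@@H](O)Cc1ccc(OCc2ccccc2)c(OCc2ccccc2)c1 | intermediate
28 | (1S,2S)-1-[(allyloxy)carbonyl]-7,8-bis(benzyloxy)-2-[3,4-bis(benzyloxy)phenyl]-1,2-dihydronaphthalene-3-carboxylic acid | OC(=O)C1=Cc2ccc(OCc3ccccc3)c(OCc3ccccc3)c2[C@@H](C(=O)OCC=C)[C@H]1c1ccc(OCc2ccccc2)c(OCc2ccccc2)c1 | intermediate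
29 | 1-allyl 3-[(2S)-3-[3,4-bis(benzyloxy)phenyl]-1-methoxy-1-oxopropan-2-yl] (1S,2S)-7,8-bis(benzyloxy)-2-[3,4-bis(benzyloxy)phenyl]-1,2-dihydronaphthalene-1,3-dicarboxylate | COC(=O)[C@H](Cc1ccc(OCc2ccccc2)c(OCc2ccccc2)c1)OC(=O)C1=Cc2ccc(OCc3ccccc3)c(OCc3ccccc3)c2[C@@H](C(=O)OCC=C)[C@H]1c1ccc(OCc2ccccc2)c(OCc2ccccc2)c1 | intermediate
30 | (1S,2S)-7,8-bis(benzyloxy)-2-[3,4-bis(benzyloxy)phenyl]-3-({[(2S)-3-[3,4-bis(benzyloxy)phenyl]-1-methoxy-1-oxopropan-2-yl]oxy}carbonyl)-1,2-dihydronaphthalene-1-carboxylic acid | COC(=O)[C@H](Cc1ccc(OCc2ccccc2)c(OCc2ccccc2)c1)OC(=O)C1=Cc2ccc(OCc3ccccc3)c(OCc3ccccc3)c2[C@@H](C(=O)O)[C@H]1c1ccc(OCc2ccccc2)c(OCc2ccccc2)c1 | intermediate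
31 | octabenzyl ether of the target: 1-[(2R)-lactate] 3-[(2S)-lactate] diester of the (1S,2S)-dihydronaphthalene diacid, all eight phenols benzylated | COC(=O)[C@H](Cc1ccc(OCc2ccccc2)c(OCc2ccccc2)c1)OC(=O)C1=Cc2ccc(OCc3ccccc3)c(OCc3ccccc3)c2[C@@H](C(=O)O[C@H](Cc2ccc(OCc3ccccc3)c(OCc3ccccc3)c2)C(=O)OC)[C@H]1c1ccc(OCc2ccccc2)c(OCc2ccccc2)c1 | intermediate
32 | CNP0237075.1 | COC(=O)[C@H](Cc1ccc(O)c(O)c1)OC(=O)C1=Cc2ccc(O)c(O)c2[C@@H](C(=O)O[C@H](Cc2ccc(O)c(O)c2)C(=O)OC)[C@H]1c1ccc(O)c(O)c1 | target

## Step count and least certain steps

Total step count: 21. Longest linear sequence: 12 steps (steps 1–4, 9, 12, 13, 17–21; the furan branch, steps 5–8, is of equal length).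

**Step 9 (key step).**
- What may go wrong: bonding of C4a to the ester-bearing furan carbon, so that the bridgehead ester ends up remote from the C8 ether. If the transition state is strongly charge-separated, the two acceptor groups disfavour positive charge at the furan carbons that become C1 and C3, and steric repulsion by the C8 ether points the same way. A second hazard is slow capture of 14 by an electron-poor diene, which gives the aryne time to be consumed by fluoride or solvent.
- Fallback (intramolecular delivery through a temporary ester tether on the C8 oxygen; sets out from 2 and 12, returns at 15):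
  - 2 is benzylated at its more acidic 4-hydroxyl (BnBr 1 equiv, NaHCO3, NaI, DMF) to 4-(benzyloxy)-2-bromo-3-hydroxybenzaldehyde F1.
  - MOMCl and i-Pr2NEt give 4-(benzyloxy)-2-bromo-3-(methoxymethoxy)benzaldehyde F2.
  - Oxidation and methanolysis as in step 3 give 4-(benzyloxy)-2-bromo-3-(methoxymethoxy)phenol F3.
  - The sequence of step 4 gives 4-(benzyloxy)-3-(methoxymethoxy)-2-(trimethylsilyl)phenyl triflate F4.
  - HCl in MeOH removes the acetal under acidic conditions, which avoid a phenoxide next to silicon, to give 4-(benzyloxy)-3-hydroxy-2-(trimethylsilyl)phenyl triflate F5.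
  - Acid 12 is alkylated with benzyl bromoacetate (K2CO3, DMF) to 2-[2-(benzyloxy)-2-oxoethyl] 4-tert-butyl furan-2,4-dicarboxylate F6.
  - Hydrogenolysis (H2, Pd/C) gives {[4-(tert-butoxycarbonyl)furan-2-carbonyl]oxy}acetic acid F7.
  - Carbodiimide coupling of F7 with F5 gives the tethered precursor 6-(benzyloxy)-3-(triflyloxy)-2-(trimethylsilyl)phenyl {[4-(tert-butoxycarbonyl)furan-2-carbonyl]oxy}acetate F8.
  - CsF in dilute MeCN then generates the aryne with the furan held so that its ester-bearing carbon can reach only C8a, and gives the bridged bis-lactone cycloadduct F9 (racemic).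
  - LiOH in THF/H2O cleaves both tether esters to (1S,4S)-7-(benzyloxy)-3-(tert-butoxycarbonyl)-8-hydroxy-1,4-dihydro-1,4-epoxynaphthalene-1-carboxylic acid F10.
  - Allyl bromide with KHCO3 gives its allyl ester F11, and BnBr with K2CO3 returns 15.

**Step 12.**
- What may go wrong: too small a rate difference between the enantiomers of 15, because the site of attack is fixed by the enoate and the catalyst must tell the bridgehead ester from the bridgehead hydrogen at a distance. Protonation of the rhodium enolate before the ring opens is a further hazard.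
- Fallback (physical resolution followed by an achiral catalyst; sets out from 15, returns at 21): the enantiomers of 15 are separated by preparative chromatography on a chiral stationary phase. The (1S,4S)-enantiomer alone is opened with 20 and [Rh(cod)OH]2 without a chiral ligand. Exo delivery then sets C2 by itself and all of the single enantiomer can be converted. No compound outside the compound list is made (F0).

**Step 13.**
- What may go wrong: conjugate reduction of the C3=C4 enoate by SmI2/HMPA in competition with cleavage of the C1–O bond, or protonation of 22 from the face of the aryl group, which would give the trans isomer.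
- Fallback (radical deoxygenation; sets out from 21, returns at 23): 21 is acylated with methyl chlorooxoacetate (DMAP, pyridine, CH2Cl2) to the tertiary methyl oxalate F12. Bu3SnH and AIBN in toluene at reflux fragment it to the C1 radical, which takes a hydrogen atom from the stannane on the face away from the C2 aryl group. The enoate is not reduced by this reagent, and thermal syn-elimination has no hydrogen to use because H2 is trans to the C1 oxygen.

**Step 20.**
- What may go wrong: elimination of the activated alcohol to the cinnamate, or slow displacement by the hindered carboxylate, with loss of material or of configurational purity at the new lactate centre.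
- Fallback (carboxylate alkylation with a preformed sulfonate; sets out from 27 and 30, returns at 31): 27 is converted with Tf2O and 2,6-lutidine at −78 °C into methyl (2S)-3-[3,4-bis(benzyloxy)phenyl]-2-(triflyloxy)propanoate F13. Acid 30 with i-Pr2NEt displaces the triflate in CH2Cl2 at −40 → 0 °C, again by SN2 with inversion and without activating the C1 carboxyl.

## Further compounds

F1 | step 9 | 4-(benzyloxy)-2-bromo-3-hydroxybenzaldehyde | O=Cc1ccc(OCc2ccccc2)c(O)c1Br
F2 | step 9 | 4-(benzyloxy)-2-bromo-3-(methoxymethoxy)benzaldehyde | O=Cc1ccc(OCc2ccccc2)c(OCOC)c1Br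
F3 | step 9 | 4-(benzyloxy)-2-bromo-3-(methoxymethoxy)phenol | Oc1ccc(OCc2ccccc2)c(OCOC)c1Br
F4 | step 9 | 4-(benzyloxy)-3-(methoxymethoxy)-2-(trimethylsilyl)phenyl triflate | COCOc1c(OCc2ccccc2)ccc(OS(=O)(=O)C(F)(F)F)c1[Si](C)(C)C
F5 | step 9 | 4-(benzyloxy)-3-hydroxy-2-(trimethylsilyl)phenyl triflate | Oc1c(OCc2ccccc2)ccc(OS(=O)(=O)C(F)(F)F)c1[Si](C)(C)C
F6 | step 9 | 2-[2-(benzyloxy)-2-oxoethyl] 4-tert-butyl furan-2,4-dicarboxylate | O=C(COC(=O)c1cc(C(=O)OC(C)(C)C)co1)OCc1ccccc1
F7 | step 9 | {[4-(tert-butoxycarbonyl)furan-2-carbonyl]oxy}acetic acid | OC(=O)COC(=O)c1cc(C(=O)OC(C)(C)C)co1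
F8 | step 9 | 6-(benzyloxy)-3-(triflyloxy)-2-(trimethylsilyl)phenyl {[4-(tert-butoxycarbonyl)furan-2-carbonyl]oxy}acetate | C[Si](C)(C)c1c(OC(=O)COC(=O)c2cc(C(=O)OC(C)(C)C)co2)c(OCc2ccccc2)ccc1OS(=O)(=O)C(F)(F)F
F9 | step 9 | bridged bis-lactone cycloadduct (C1 carboxyl linked through O–CH2–C(=O) to the C8 oxygen; racemate, shown as the enantiomer that corresponds to 15) | O=C1COC(=O)[C@@]23O[C@@H](c4ccc(OCc5ccccc5)c(O1)c42)C(C(=O)OC(C)(C)C)=C3
F10 | step 9 | (1S,4S)-7-(benzyloxy)-3-(tert-butoxycarbonyl)-8-hydroxy-1,4-dihydro-1,4-epoxynaphthalene-1-carboxylic acid (racemate) | OC(=O)[C@@]12O[C@@H](c3ccc(OCc4ccccc4)c(O)c31)C(C(=O)OC(C)(C)C)=C2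
F11 | step 9 | 1-allyl 3-tert-butyl (1S,4S)-7-(benzyloxy)-8-hydroxy-1,4-dihydro-1,4-epoxynaphthalene-1,3-dicarboxylate (racemate) | C=CCOC(=O)[C@@]12O[C@@H](c3ccc(OCc4ccccc4)c(O)c31)C(C(=O)OC(C)(C)C)=C2
F0 | step 12 | none | none
F12 | step 13 | C1 methyl oxalate of 21 | CC(C)(C)OC(=O)C1=Cc2ccc(OCc3ccccc3)c(OCc3ccccc3)c2[C@](OC(=O)C(=O)OC)(C(=O)OCC=C)[C@H]1c1ccc(OCc2ccccc2)c(OCc2ccccc2)c1
F13 | step 20 | methyl (2S)-3-[3,4-bis(benzyloxy)phenyl]-2-(triflyloxy)propanoate | COC(=O)[C@@H](OS(=O)(=O)C(F)(F)F)Cc1ccc(OCc2ccccc2)c(OCc2ccccc2)c1
A1 | alternative 1 | hexa-MOM-protected target with free C7 phenol | COC(=O)[C@H](Cc1ccc(OCOC)c(OCOC)c1)OC(=O)C1=Cc2ccc(O)c(OCOC)c2[C@@H](C(=O)O[C@H](Cc2ccc(OCOC)c(OCOC)c2)C(=O)OC)[C@H]1c1ccc(OCOC)c(OCOC)c1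
A2 | alternative 1 | open-chain bis-enoate (cinnamate on C4a, α-aryl acrylate on C8a, free C7 phenol) | COC(=O)[C@H](Cc1ccc(OCOC)c(OCOC)c1)OC(=O)/C=C/c1ccc(O)c(OCOC)c1/C(C(=O)O[C@H](Cc1ccc(OCOC)c(OCOC)c1)C(=O)OC)=C\c1ccc(OCOC)c(OCOC)c1
A3 | alternative 2 | 1,1-di-tert-butyl 3-methyl 2-aryl-1,2-dihydronaphthalene-1,1,3-tricarboxylate | COC(=O)C1=Cc2ccc(OCc3ccccc3)c(OCc3ccccc3)c2C(C(=O)OC(C)(C)C)(C(=O)OC(C)(C)C)[C@H]1c1ccc(OCc2ccccc2)c(OCc2ccccc2)c1
A4 | alternative 2 | di-tert-butyl 2-{2,3-bis(benzyloxy)-6-[(Z)-2-iodo-3-methoxy-3-oxoprop-1-enyl]phenyl}malonate | COC(=O)/C(I)=C/c1ccc(OCc2ccccc2)c(OCc2ccccc2)c1C(C(=O)OC(C)(C)C)C(=O)OC(C)(C)C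
A5 | alternative 2 | 3,4-bis(benzyloxy)benzaldehyde tosylhydrazone | Cc1ccc(cc1)S(=O)(=O)N/N=C/c1ccc(OCc2ccccc2)c(OCc2ccccc2)c1
A6 | alternative 3 | cis peri-lactone (C1 carboxyl on the C8 oxygen) | COC(=O)[C@H](Cc1ccc(OCOC)c(OCOC)c1)OC(=O)C1=Cc2ccc(OCOC)c3c2[C@@H](C(=O)O3)[C@H]1c1ccc(OCOC)c(OCOC)c1
A7 | alternative 3 | C8 hydroxy C1 carboxylic acid, either C1 epimer | COC(=O)[C@H](Cc1ccc(OCOC)c(OCOC)c1)OC(=O)C1=Cc2ccc(OCOC)c(O)c2C(C(=O)O)[C@H]1c1ccc(OCOC)c(OCOC)c1
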